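**Retrosynthetic overview**
1. Target 25 ⇐ acetonide hydrolysis and face-selective hydrogenation of diene 23 ⇐ Wittig union of tetracyclic enone 17 with the C8–glycerol ylide 22 (chain, C10 stereocentre and glycerol come last).
2. Enone 17 ⇐ formal [3+3] annulation of ladderene carbaldehyde 13 with tert-butyl acetoacetate 14 (Michael addition, aldol condensation, loss of the ester as isobutene and CO2). It closes the six-membered ring onto rings A–C and sets both ring-fusion stereocentres.
3. Enabling feature: in 13 the strained cyclobutene C3=C4 of ring A carries the formyl group on C3. Ring carbon C4 and the exocyclic formyl carbon are therefore 1,3-related electrophiles that a three-carbon 1,3-dinucleophile can bridge, and only the exo face of C4 (anti to ring B) is open.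
4. 13 ⇐ enoate 11 ⇐ oxidative decarboxylation of hemiester 10 ⇐ alkaloid desymmetrisation of meso anhydride 9. The carboxyl group is a temporary carrier of the absolute configuration and is extruded as CO2 once it has fixed which alkene carbon bears the ester.
5. 9 ⇐ [2+2] photocycloaddition of maleic anhydride (ring A) to bicyclo[2.2.0]hex-2-ene 7 ⇐ Ramberg–Bäcklund ring contraction with SO2 extrusion (ring B) of a thiolane fused to the cyclobutane (ring C) of commercial anhydride 1. Ring order: C, B, A, six-membered ring.

Key step: step 11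

**Remarks**
- Locants: tricyclic compounds use tricyclo[4.2.0.0(2,5)]octane numbering (ring A = C2–C5, ring B = C1, C2, C5, C6, ring C = C1, C6, C7, C8). Tetracyclic compounds use tetracyclo[6.4.0.0(2,7).0(3,6)]dodecane numbering (ring A = C1, C2, C7, C8; ring B = C2, C3, C6, C7; ring C = C3–C6; six-membered ring = C1, C8–C12). C3, C4 and the formyl carbon of 13 become C1, C8 and C12 of 17.
- Assumption: quinidine is taken to open 9 in the sense that gives 10; if the sense is opposite, its pseudo-enantiomer quinine is used under the same conditions.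
- Assumption: 2,2-dimethyl-1,3-dioxan-5-ol (18) is taken as a catalogue compound.
- Only the target and 24 carry full CIP descriptors; for the other chiral compounds the SMILES defines the absolute configuration.

**Route**

Step 1
Reactants: 1 cis-cyclobutane-1,2-dicarboxylic anhydride
Product: 2 cis-cyclobutane-1,2-diyldimethanol
Conditions: LiAlH4, THF, 0 °C to reflux; aq. NaOH work-up
Reagents that add atoms: none
Why: Hydride reduction of the cyclic anhydride gives the diol without touching the cis ring stereocentres.

Step 2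
Reactants: 2 cis-cyclobutane-1,2-diyldimethanol
Product: 3 cis-cyclobutane-1,2-diylbis(methylene) dimethanesulfonate
Conditions: MsCl, Et3N, CH2Cl2, 0 °C
Reagents that add atoms: methanesulfonyl chloride, CS(=O)(=O)Cl
Why: Standard mesylation turns both primary hydroxyls into leaving groups.

Step 3
Reactants: 3 cis-cyclobutane-1,2-diylbis(methylene) dimethanesulfonate
Product: 4 cis-3-thiabicyclo[3.2.0]heptane
Conditions: Na2S·9H2O, DMSO, 80 °C
Reagents that add atoms: sodium sulfide (Na2S), [Na+].[Na+].[S-2]
Why: Double SN2 displacement by sulfide closes the five-membered thiolane (5-exo-tet) with the cis cyclobutane geometry retained.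

Step 4
Reactants: 4 cis-3-thiabicyclo[3.2.0]heptane
Product: 6 2-chloro-cis-3-thiabicyclo[3.2.0]heptane 3,3-dioxide (racemic, chlorine epimers), via 2-chloro-3-thiabicyclo[3.2.0]heptane 5 (not isolated)
Conditions: NCS, CH2Cl2, 0 °C to rt; then mCPBA (2.2 equiv), 0 °C to rt
Reagents that add atoms: N-chlorosuccinimide, O=C1CCC(=O)N1Cl; mCPBA, OOC(=O)c1cccc(Cl)c1
Why: α-Chlorination of the sulfide through its chlorosulfonium ion, then peracid oxidation, is the standard entry to the α-chloro sulfone for a Ramberg–Bäcklund reaction; the chlorine configuration is inconsequential.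

Step 5
Reactants: 6 2-chloro-cis-3-thiabicyclo[3.2.0]heptane 3,3-dioxide
Product: 7 cis-bicyclo[2.2.0]hex-2-ene
Conditions: KOtBu, DMSO, rt; volatile product distilled into a cold trap and used as a solution
Reagents that add atoms: none
Why: Ramberg–Bäcklund reaction: base-induced 1,3-elimination with extrusion of SO2 contracts the five-membered sulfone ring to the cyclobutene (ring B), the cis fusion to ring C being retained.

Step 6
Reactants: 7 cis-bicyclo[2.2.0]hex-2-ene; 8 maleic anhydride
Product: 9 meso-cis,anti,cis-tricyclo[4.2.0.0(2,5)]octane-3,4-dicarboxylic anhydride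
Conditions: hν (Pyrex-filtered Hg lamp), acetophenone (0.2 equiv), EtOAc, −10 °C; recrystallisation
Reagents that add atoms: none
Why: Triplet-sensitised [2+2] photocycloaddition of maleic anhydride to a strained cycloalkene: addition to the exo face of 7 places ring A anti to ring C, the anhydride ring enforces the cis relationship of the two carboxyl carbons, and the orientation with the anhydride turned away from ring B should predominate for steric reasons.

Step 7
Reactants: 9 meso-cis,anti,cis-tricyclo[4.2.0.0(2,5)]octane-3,4-dicarboxylic anhydride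
Product: 10 cis-4-(methoxycarbonyl)-anti-tricyclo[4.2.0.0(2,5)]octane-3-carboxylic acid, single enantiomer (acid-bearing C3 R, ester-bearing C4 S; SMILES defines the rest)
Conditions: quinidine (1.1 equiv), MeOH (3 equiv), toluene, −55 °C; aq. HCl work-up (alkaloid recovered)
Reagents that add atoms: methanol, CO
Why: Cinchona-alkaloid-mediated enantioselective methanolysis of a meso cyclic anhydride: the chiral amine base differentiates the two enantiotopic carbonyl groups, which fixes the absolute configuration of the whole series.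

Step 8
Reactants: 10 cis-4-(methoxycarbonyl)-anti-tricyclo[4.2.0.0(2,5)]octane-3-carboxylic acid
Product: 11 methyl anti-tricyclo[4.2.0.0(2,5)]oct-3-ene-3-carboxylate (single enantiomer)
Conditions: Pb(OAc)4 (1.2 equiv), Cu(OAc)2 (0.1 equiv), pyridine, benzene, 80 °C
Reagents that add atoms: none
Why: Oxidative decarboxylation with lead tetraacetate and a copper salt: the tetravalent lead carboxylate gives the cyclobutyl radical, which divalent copper oxidises with loss of the β-hydrogen α to the ester (the only other β-hydrogen is at a ring-fusion carbon and would give an impossibly strained alkene), so the two stereocentres made in step 7 vanish while their information survives as the position of the ester on the alkene.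

Step 9
Reactants: 11 methyl anti-tricyclo[4.2.0.0(2,5)]oct-3-ene-3-carboxylate
Product: 12 (anti-tricyclo[4.2.0.0(2,5)]oct-3-en-3-yl)methanol
Conditions: iBu2AlH (2.2 equiv), CH2Cl2, −78 °C; aq. potassium sodium tartrate (KNaC4H4O6) work-up
Reagents that add atoms: none
Why: 1,2-Reduction of an α,β-unsaturated ester by diisobutylaluminium hydride at low temperature gives the allylic alcohol and leaves the strained alkene alone.

Step 10
Reactants: 12 (anti-tricyclo[4.2.0.0(2,5)]oct-3-en-3-yl)methanol
Product: 13 anti-tricyclo[4.2.0.0(2,5)]oct-3-ene-3-carbaldehyde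
Conditions: MnO2 (excess), CH2Cl2, rt; filtered and used at once as a solution
Reagents that add atoms: none
Why: Chemoselective oxidation of an allylic alcohol by MnO2 under neutral conditions gives the sensitive enal.

Step 11
Reactants: 13 anti-tricyclo[4.2.0.0(2,5)]oct-3-ene-3-carbaldehyde; 14 tert-butyl acetoacetate
Product: 17 cis,anti,cis,anti,cis-tetracyclo[6.4.0.0(2,7).0(3,6)]dodec-11-en-10-one (single enantiomer), via Michael adduct 15 (not isolated), via tert-butyl ester enone 16 (not isolated)
Conditions: 14 (1.2 equiv), DBU (0.1 equiv), toluene, 0 °C to rt; then p-TsOH·H2O (0.3 equiv), 80 °C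
Reagents that add atoms: none
Why: Base-catalysed Michael addition of the acetoacetate α-carbon to C4 of 13 (new C8–C9 bond) gives keto aldehyde 15, whose methyl ketone enolate attacks the formyl carbon in an intramolecular aldol reaction (new C11–C12 bond); acid then dehydrates the aldol to 16, cleaves the tert-butyl ester as isobutene and decarboxylates the β-keto acid to 17. The closest known reaction type is the formal [3+3] Michael–aldol condensation of β-keto esters with α,β-unsaturated aldehydes to cyclohex-2-enones, a Robinson-type annulation in which the enal supplies three ring carbons. The six-membered ring closes in a 6-(enolendo)-exo-trig aldol step followed by E1cB dehydration. C8 is set by attack on the exo face of the cyclobutene, anti to ring B, the only open face of a bicyclo[2.2.0]hex-2-ene unit; C1 is α to the formyl group in 15 and epimerisable, so it is funnelled into the cis ring fusion, through which closure is fast and which is the more stable fusion of a bicyclo[4.2.0]octane. The step needs 1,4- over 1,2-addition and exo face selectivity: strain release on rehybridising the cyclobutene carbon, the soft doubly stabilised nucleophile and the reversibility of any 1,2-adduct under the amine base should secure the first, the folded ladder the second. The absolute configuration is inherited from 13, since no stereocentre of rings B and C is touched.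

Step 12
Reactants: 18 2,2-dimethyl-1,3-dioxan-5-ol; 19 1,8-dibromooctane
Product: 20 5-[(8-bromooctyl)oxy]-2,2-dimethyl-1,3-dioxane
Conditions: NaH (1.2 equiv), DMF, 0 °C; then 19 (3 equiv), rt
Reagents that add atoms: none
Why: Williamson ether synthesis of the secondary alkoxide with a primary bromide; the excess of dibromide suppresses double alkylation.

Step 13
Reactants: 20 5-[(8-bromooctyl)oxy]-2,2-dimethyl-1,3-dioxane
Product: 21 {8-[(2,2-dimethyl-1,3-dioxan-5-yl)oxy]octyl}triphenylphosphonium bromide
Conditions: PPh3 (1.1 equiv), MeCN, reflux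
Reagents that add atoms: triphenylphosphine, c1ccc(cc1)P(c1ccccc1)c1ccccc1
Why: SN2 quaternisation of the phosphine by the primary bromide under neutral conditions that leave the acetonide intact.

Step 14
Reactants: 17 cis,anti,cis,anti,cis-tetracyclo[6.4.0.0(2,7).0(3,6)]dodec-11-en-10-one; 21 {8-[(2,2-dimethyl-1,3-dioxan-5-yl)oxy]octyl}triphenylphosphonium bromide
Product: 23 2,2-dimethyl-5-{[8-(tetracyclo[6.4.0.0(2,7).0(3,6)]dodec-11-en-10-ylidene)octyl]oxy}-1,3-dioxane (E/Z mixture), via ylide 22 (not isolated)
Conditions: 21 (1.5 equiv), KN(SiMe3)2 (1.4 equiv), THF, −78 to 0 °C; then 17, −78 °C to rt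
Reagents that add atoms: none
Why: Wittig olefination of the enone carbonyl by the non-stabilised ylide (1,2-attack) joins the chain to C10; the geometry of the new exocyclic alkene is irrelevant because it is hydrogenated next.

Step 15
Reactants: 23 2,2-dimethyl-5-{[8-(tetracyclo[6.4.0.0(2,7).0(3,6)]dodec-11-en-10-ylidene)octyl]oxy}-1,3-dioxane
Product: 24 2,2-dimethyl-5-({8-[(1R,2S,3S,6R,7R,8S,10S)-tetracyclo[6.4.0.0(2,7).0(3,6)]dodecan-10-yl]octyl}oxy)-1,3-dioxane
Conditions: H2 (3 bar), 5% Rh on Al2O3, EtOAc, rt
Reagents that add atoms: none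
Why: Heterogeneous catalytic hydrogenation saturates both alkenes, and hydrogen should reach C10 from the face of the six-membered ring opposite to fused ring A (whose C2–H and C7–H screen the other face), which places the chain cis to ring A as required (10S).

Step 16
Reactants: 24 2,2-dimethyl-5-({8-[(1R,2S,3S,6R,7R,8S,10S)-tetracyclo[6.4.0.0(2,7).0(3,6)]dodecan-10-yl]octyl}oxy)-1,3-dioxane
Product: 25 2-({8-[(1R,2S,3S,6R,7R,8S,10S)-tetracyclo[6.4.0.0(2,7).0(3,6)]dodecan-10-yl]octyl}oxy)propane-1,3-diol
Conditions: AcOH/H2O (4:1), 40 °C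
Reagents that add atoms: none
Why: Acid-catalysed hydrolysis of the isopropylidene acetal liberates the 1,3-diol; the saturated hydrocarbon core and the ether are inert.

**Compound list**
1 | cis-cyclobutane-1,2-dicarboxylic anhydride | O=C1OC(=O)[C@H]2CC[C@@H]12 | starting material
2 | cis-cyclobutane-1,2-diyldimethanol | OC[C@H]1CC[C@H]1CO | intermediate
3 | cis-cyclobutane-1,2-diylbis(methylene) dimethanesulfonate | CS(=O)(=O)OC[C@H]1CC[C@H]1COS(C)(=O)=O | intermediate
4 | cis-3-thiabicyclo[3.2.0]heptane | S1C[C@H]2CC[C@H]2C1 | intermediate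
5 | 2-chloro-cis-3-thiabicyclo[3.2.0]heptane (racemic, Cl epimers; one enantiomer drawn) | S1C[C@H]2CC[C@H]2C1Cl | intermediate
6 | 2-chloro-cis-3-thiabicyclo[3.2.0]heptane 3,3-dioxide (racemic, Cl epimers; one enantiomer drawn) | O=S1(=O)C[C@H]2CC[C@H]2C1Cl | intermediate
7 | cis-bicyclo[2.2.0]hex-2-ene | C1=C[C@H]2CC[C@@H]12 | intermediate
8 | maleic anhydride | O=C1OC(=O)C=C1 | starting material
9 | meso-cis,anti,cis-tricyclo[4.2.0.0(2,5)]octane-3,4-dicarboxylic anhydride | O=C1[C@@H]2[C@H](C(=O)O1)[C@H]3[C@@H]4CC[C@@H]4[C@@H]23 | intermediate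
10 | cis-4-(methoxycarbonyl)-anti-tricyclo[4.2.0.0(2,5)]octane-3-carboxylic acid | COC(=O)[C@@H]1[C@H](C(=O)O)[C@H]2[C@@H]3CC[C@@H]3[C@@H]12 | intermediate
11 | methyl anti-tricyclo[4.2.0.0(2,5)]oct-3-ene-3-carboxylate | COC(=O)C1=C[C@H]2[C@@H]3CC[C@@H]3[C@@H]12 | intermediate
12 | (anti-tricyclo[4.2.0.0(2,5)]oct-3-en-3-yl)methanol | OCC1=C[C@H]2[C@@H]3CC[C@@H]3[C@@H]12 | intermediate
13 | anti-tricyclo[4.2.0.0(2,5)]oct-3-ene-3-carbaldehyde | O=CC1=C[C@H]2[C@@H]3CC[C@@H]3[C@@H]12 | intermediate
14 | tert-butyl acetoacetate | CC(=O)CC(=O)OC(C)(C)C | starting material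
15 | tert-butyl 2-(4-formyl-anti-tricyclo[4.2.0.0(2,5)]octan-3-yl)-3-oxobutanoate (cis on ring A, side-chain epimers) | O=C[C@@H]1[C@H](C(C(C)=O)C(=O)OC(C)(C)C)[C@H]2[C@@H]3CC[C@@H]3[C@@H]12 | intermediate
16 | tert-butyl 10-oxotetracyclo[6.4.0.0(2,7).0(3,6)]dodec-11-ene-9-carboxylate (C9 epimers) | O=C1C=C[C@@H]2[C@H](C1C(=O)OC(C)(C)C)[C@H]1[C@@H]3CC[C@@H]3[C@@H]21 | intermediate
17 | cis,anti,cis,anti,cis-tetracyclo[6.4.0.0(2,7).0(3,6)]dodec-11-en-10-one | O=C1C=C[C@@H]2[C@H](C1)[C@H]1[C@@H]3CC[C@@H]3[C@@H]21 | intermediate
18 | 2,2-dimethyl-1,3-dioxan-5-ol | CC1(C)OCC(O)CO1 | starting material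
19 | 1,8-dibromooctane | BrCCCCCCCCBr | starting material
20 | 5-[(8-bromooctyl)oxy]-2,2-dimethyl-1,3-dioxane | CC1(C)OCC(CO1)OCCCCCCCCBr | intermediate
21 | {8-[(2,2-dimethyl-1,3-dioxan-5-yl)oxy]octyl}triphenylphosphonium bromide | CC1(C)OCC(CO1)OCCCCCCCC[P+](c1ccccc1)(c1ccccc1)c1ccccc1.[Br-] | intermediate
22 | {8-[(2,2-dimethyl-1,3-dioxan-5-yl)oxy]octylidene}triphenylphosphorane | CC1(C)OCC(CO1)OCCCCCCCC=P(c1ccccc1)(c1ccccc1)c1ccccc1 | intermediate
23 | 2,2-dimethyl-5-{[8-(tetracyclo[6.4.0.0(2,7).0(3,6)]dodec-11-en-10-ylidene)octyl]oxy}-1,3-dioxane (E/Z mixture) | CC1(C)OCC(CO1)OCCCCCCCC=C1C=C[C@@H]2[C@H](C1)[C@H]1[C@@H]3CC[C@@H]3[C@@H]21 | intermediate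
24 | 2,2-dimethyl-5-({8-[(1R,2S,3S,6R,7R,8S,10S)-tetracyclo[6.4.0.0(2,7).0(3,6)]dodecan-10-yl]octyl}oxy)-1,3-dioxane | CC1(C)OCC(CO1)OCCCCCCCC[C@H]1CC[C@@H]2[C@H](C1)[C@H]1[C@@H]3CC[C@@H]3[C@@H]21 | intermediate
25 | 2-({8-[(1R,2S,3S,6R,7R,8S,10S)-tetracyclo[6.4.0.0(2,7).0(3,6)]dodecan-10-yl]octyl}oxy)propane-1,3-diol | OCC(CO)OCCCCCCCC[C@H]1CC[C@@H]2[C@H](C1)[C@H]1[C@@H]3CC[C@@H]3[C@@H]21 | target

**Step count and risks**
Total: 16 steps. Longest linear sequence: 14 steps (steps 1–11, 14–16); steps 12 and 13 form the side branch.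

Steps most likely to fail:

1. Step 11 (key step). What may go wrong: 1,2-addition or condensation at the formyl group, base-induced oligomerisation of the strained enal before the conjugate addition, or O-cyclisation of the keto aldehyde to a pyran in place of the carbocyclic aldol. Fallback (the two bonds are made separately, the first at the ester oxidation level where no 1,2-pathway exists): setting out from enoate 11, conjugate addition of 14 (KOtBu cat., THF/tBuOH, rt) should give the Michael adduct F1. Treatment with CF3CO2H and then heat (toluene, 90 °C) should give keto ester F2. LiAlH4 should give diol F3, and Swern oxidation the keto aldehyde F4. Aldol condensation of F4 (pyrrolidine/AcOH cat., toluene, 60 °C) should close the ring, the epimerisable C3 being funnelled into the cis fusion, and the route is rejoined at enone 17.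

2. Step 15. What may go wrong: insufficient facial discrimination when hydrogen is delivered to C10, made worse by migration of the exocyclic alkene before reduction. Fallback (catalyst control in place of substrate control; it also bypasses step 14): setting out from 17, conjugate reduction with LiBH(sBu)3 (THF, −78 °C) and trapping of the enolate with N-(5-chloropyridin-2-yl)-1,1,1-trifluoro-N-(trifluoromethylsulfonyl)methanesulfonamide should give the enol triflate F5. Cross-coupling catalysed by Fe(acac)3 (THF/NMP, −20 °C) with the Grignard reagent F6, made from bromide 20 and Mg in THF, should give the trisubstituted cyclohexene F7. Hydrogenation with a chiral cationic iridium phosphine–oxazoline complex, [Ir(cod)(L)][B(C6H3(CF3)2)4] (L = tBu-PHOX), using the ligand enantiomer whose facial preference matches the substrate bias, should give 24, where the route is rejoined.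

3. Step 8. What may go wrong: capture of the cyclobutyl radical by acetate or by the product enoate in place of oxidative elimination. Fallback (halodecarboxylation followed by a polar elimination): setting out from 10, decarboxylative iodination (PhI(OAc)2, I2, visible light, CH2Cl2, reflux) should give the β-iodo ester F8. E1cB elimination with DBU (CH2Cl2, rt), which can only remove the hydrogen α to the ester, should return the route to 11.

**Further compounds**
F1 | step 11 | methyl 4-[1-(tert-butoxy)-1,3-dioxobutan-2-yl]-anti-tricyclo[4.2.0.0(2,5)]octane-3-carboxylate (C3 and side-chain epimers; cis isomer drawn) | COC(=O)[C@@H]1[C@H](C(C(C)=O)C(=O)OC(C)(C)C)[C@H]2[C@@H]3CC[C@@H]3[C@@H]12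
F2 | step 11 | methyl 4-(2-oxopropyl)-anti-tricyclo[4.2.0.0(2,5)]octane-3-carboxylate (cis isomer drawn) | COC(=O)[C@@H]1[C@H](CC(C)=O)[C@H]2[C@@H]3CC[C@@H]3[C@@H]12
F3 | step 11 | 1-[4-(hydroxymethyl)-anti-tricyclo[4.2.0.0(2,5)]octan-3-yl]propan-2-ol (carbinol epimers) | OC[C@@H]1[C@H](CC(C)O)[C@H]2[C@@H]3CC[C@@H]3[C@@H]12
F4 | step 11 | 4-(2-oxopropyl)-anti-tricyclo[4.2.0.0(2,5)]octane-3-carbaldehyde | O=C[C@@H]1[C@H](CC(C)=O)[C@H]2[C@@H]3CC[C@@H]3[C@@H]12
F5 | step 15 | tetracyclo[6.4.0.0(2,7).0(3,6)]dodec-10-en-10-yl trifluoromethanesulfonate | O=S(=O)(OC1=CC[C@@H]2[C@H](C1)[C@H]1[C@@H]3CC[C@@H]3[C@@H]21)C(F)(F)F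
F6 | step 15 | {8-[(2,2-dimethyl-1,3-dioxan-5-yl)oxy]octyl}magnesium bromide | CC1(C)OCC(CO1)OCCCCCCCC[Mg]Br
F7 | step 15 | 2,2-dimethyl-5-{[8-(tetracyclo[6.4.0.0(2,7).0(3,6)]dodec-10-en-10-yl)octyl]oxy}-1,3-dioxane | CC1(C)OCC(CO1)OCCCCCCCCC1=CC[C@@H]2[C@H](C1)[C@H]1[C@@H]3CC[C@@H]3[C@@H]21
F8 | step 8 | methyl 4-iodo-anti-tricyclo[4.2.0.0(2,5)]octane-3-carboxylate (iodide epimers) | COC(=O)[C@@H]1C(I)[C@H]2[C@@H]3CC[C@@H]3[C@@H]12
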